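## Retrosynthetic overview

- The target is cut back to its methyl ester. The ester is then disconnected at a single carbon, C2 of the dihydropyran ring (ring B), through both O1–C2 and C2–C1′. Chroman locants are O1, C2, C3, C4, C4a, C8a; the side chain runs C1′ to C6′ counted from C2.
- This leaves an N-sulfonylhydrazone of a simple methyl ketone, which is the carbene precursor and already carries phenol O1, and a (1E,3E)-dienyl iodide. One palladium cycle (carbene formation, dienyl migration, η3-allyl, O-attack) joins them, closes ring B and sets (R)-C2.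
- Enabling feature: C2 is bound to O1, to CH3 and C3H2 (a former methyl-ketone carbon) and to C1′ of the C1′=C2′–C3′=C4′ diene (an allyl terminus). O1 reaches C2 through C8a–C4a–C4–C3 as a six-membered ring.
- The ketone comes from a Heck reaction of an iodophenol ester with but-3-en-2-ol. The dienyl iodide comes from dihydro-β-ionone by alkyne formation, methylalumination–iodination, ethynylation and hydrozirconation–iodination.
- Ring order: benzene ring A and cyclohexene ring C are bought. Ring B is the only ring that is made, and it closes last.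

Key step: step 7

Assumption: the sense of induction of the chiral ligand in step 7 cannot be read from precedent, so the (1R,2R) ligand is written; its equally available (1S,2S) antipode would be used if a first run shows the opposite sense.

## Route

Step 1
Reactants: 1 methyl 4-hydroxy-3-iodobenzoate; 2 but-3-en-2-ol (racemic)
Product: 3 methyl 4-hydroxy-3-(3-oxobutyl)benzoate
Conditions: Pd(OAc)2 (3 mol %), n-Bu4NCl, NaHCO3, DMF, 50 °C
Reagents that add atoms: none
Why: Heck reaction of an aryl iodide with a secondary allylic alcohol, in which aryl palladation at the terminal carbon and β-hydride elimination toward the carbinol C–H give the enol and hence the methyl ketone directly, while the bicarbonate base leaves the phenol and the ester alone.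

Step 2
Reactants: 3 methyl 4-hydroxy-3-(3-oxobutyl)benzoate
Product: 4 methyl 4-hydroxy-3-[(3E)-3-{2-[2-(trifluoromethyl)benzenesulfonyl]hydrazinylidene}butyl]benzoate
Conditions: 2-(CF3)C6H4SO2NHNH2 (1.05 equiv), MeOH, 23 °C
Reagents that add atoms: 2-(trifluoromethyl)benzenesulfonohydrazide, NNS(=O)(=O)c1ccccc1C(F)(F)F
Why: Acid-free condensation of a ketone with a sulfonyl hydrazide, the 2-(trifluoromethyl)benzenesulfonyl group being chosen because its hydrazone salts undergo the Bamford–Stevens reaction to the diazoalkane far below the temperature that tosylhydrazones need, and the C=N geometry being irrelevant because it is lost in step 7.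

Step 3
Reactants: 5 dihydro-β-ionone, 4-(2,6,6-trimethylcyclohex-1-en-1-yl)butan-2-one
Product: 7 2-(but-3-yn-1-yl)-1,3,3-trimethylcyclohex-1-ene, via enol diethyl phosphate 6 (not isolated)
Conditions: LiN(iPr)2 (1.1 equiv), THF, −78 °C; ClP(O)(OEt)2, −78 to 23 °C; then LiN(iPr)2 (2.3 equiv), THF, −78 to 23 °C; H2O
Reagents that add atoms: diethyl chlorophosphate, CCOP(=O)(Cl)OCC (its atoms stay in 6 only)
Why: Kinetic deprotonation at the methyl group, O-phosphorylation and base-induced β-elimination of the terminal enol phosphate form the standard conversion of a methyl ketone into a terminal alkyne, and the tetrasubstituted alkene of ring C is inert to the amide base.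

Step 4
Reactants: 7 2-(but-3-yn-1-yl)-1,3,3-trimethylcyclohex-1-ene
Product: 9 2-[(3E)-4-iodo-3-methylbut-3-en-1-yl]-1,3,3-trimethylcyclohex-1-ene, via alkenyldimethylalane 8 (not isolated)
Conditions: Me3Al (2 equiv), Cp2ZrCl2 (20 mol %), CH2Cl2, 0 to 23 °C; then I2, THF, −30 to 0 °C
Reagents that add atoms: trimethylaluminium, C[Al](C)C; iodine, [I][I]
Why: Negishi carboalumination (zirconium-catalysed methylalumination) adds CH3 and Al syn across the terminal alkyne with Al at the terminus, so that iodinolysis with retention fixes the E geometry of the future C3′=C4′ bond.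

Step 5
Reactants: 9 2-[(3E)-4-iodo-3-methylbut-3-en-1-yl]-1,3,3-trimethylcyclohex-1-ene
Product: 10 1,3,3-trimethyl-2-[(3E)-3-methylhex-3-en-5-yn-1-yl]cyclohex-1-ene
Conditions: HC≡CMgBr, ZnBr2, THF, 0 °C; then 9, Pd(PPh3)4 (3 mol %), 23 °C
Reagents that add atoms: ethynylmagnesium bromide, C#C[Mg]Br
Why: Negishi coupling of an alkenyl iodide with ethynylzinc bromide proceeds with retention of the alkene geometry and delivers the terminal enyne without a protecting group.

Step 6
Reactants: 10 1,3,3-trimethyl-2-[(3E)-3-methylhex-3-en-5-yn-1-yl]cyclohex-1-ene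
Product: 12 2-[(3E,5E)-6-iodo-3-methylhexa-3,5-dien-1-yl]-1,3,3-trimethylcyclohex-1-ene, via dienylzirconocene chloride 11 (not isolated)
Conditions: Cp2Zr(H)Cl (1.2 equiv), THF, 23 °C, dark; then I2 (1.0 equiv), THF, −78 °C; aq. Na2S2O3
Reagents that add atoms: iodine, [I][I]; Cp2Zr(H)Cl, [H][Zr](Cl)(C1C=CC=C1)C1C=CC=C1 (its atoms stay in 11 only)
Why: Hydrozirconation adds H and Zr syn to the terminal alkyne with Zr at the terminus and ignores the tri- and tetrasubstituted alkenes, so that iodinolysis with retention fixes the E geometry of the future C1′=C2′ bond.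

Step 7
Reactants: 4 N-sulfonylhydrazone of ketone 3 (1.3 equiv); 12 (1E,3E)-dienyl iodide (1.0 equiv)
Product: 14 methyl (2R)-2-methyl-2-[(1E,3E)-4-methyl-6-(2,6,6-trimethylcyclohex-1-en-1-yl)hexa-1,3-dien-1-yl]-3,4-dihydro-2H-chromene-6-carboxylate, via diazoalkane 13 (not isolated)
Conditions: 4, LiOt-Bu (2.1 equiv per 4), THF, 0 °C; slow addition to 12, Pd2(dba)3·CHCl3 (2.5 mol %), (1R,2R)-N,N′-bis[2-(diphenylphosphanyl)benzoyl]cyclohexane-1,2-diamine (7.5 mol %), THF, 40 °C
Reagents that add atoms: none
Why: Proposed new method: LiOt-Bu converts 4 into diazoalkane 13 (Bamford–Stevens reaction) while zerovalent palladium inserts into the C–I bond of 12 with retention; the dienyl complex of divalent palladium takes up 13 with loss of N2 to give a palladium carbene at the future C2, the dienyl group migrates onto this carbon (C2–C1′ bond), the tertiary σ-allyl species collapses to the syn-η3-allyl complex spanning C2–C1′–C2′, and the tethered phenoxide O1 attacks C2 anti to the metal (O1–C2 bond), which returns zerovalent palladium. The closest known reaction types are the carbenylative amination of vinyl iodides with N-sulfonylhydrazones (same carbene insertion, η3-allyl formation and intramolecular capture, also known with chiral phosphines) and the palladium-catalysed asymmetric allylic etherification of phenol allyl carbonates, which closes 2-methyl-2-vinylchromans at the same kind of fully substituted allyl terminus; new are the dialkyl carbene, the oxygen nucleophile and the fact that both new bonds end at the carbene carbon. Ring B closes in the 6-exo mode, O1 bonding to the allyl terminus C2 with C1′=C2′ left outside the ring, whereas attack at C2′ or C4′ would need an eight- or ten-membered ring. C2, the only new stereocentre, is controlled by the chiral bisphosphine, which has to tell CH3 from the CH2CH2Ar arm of the carbene in the migratory insertion; anti attack then passes this on with inversion, and because the two faces of the E-configured allyl unit cannot interchange by η3–η1–η3 motion without turning the C1′=C2′ bond to Z, the information is not lost before ring closure. The step needs ring closure to outrun β-hydride elimination from CH3 or C3–H, the usual fate of such hydrazone couplings: the adjacent C1′=C2′ bond captures the metal as η3-allyl at once, the chelating ligand leaves no free cis site in that cationic complex, and the nucleophile is a preformed, intramolecular and only weakly basic 4-carbomethoxyphenoxide. Both E double bonds come unchanged from 12, since oxidative addition and migration keep the alkene geometry and the diene substituent sits syn on the allyl unit.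

Step 8
Reactants: 14 methyl ester of the target
Product: 15 (2R)-2-methyl-2-[(1E,3E)-4-methyl-6-(2,6,6-trimethylcyclohex-1-en-1-yl)hexa-1,3-dien-1-yl]-3,4-dihydro-2H-chromene-6-carboxylic acid (CNP0265961.1)
Conditions: LiOH, THF/MeOH/H2O, 40 °C; then aq. KHSO4 to pH 4, 0 °C
Reagents that add atoms: lithium hydroxide, [Li+].[OH-]
Why: Saponification by acyl–oxygen cleavage touches neither the base-stable tertiary allylic aryl ether nor C2, and the cold, mildly acidic work-up avoids ionisation of the O1–C2 bond.

## Compound list

1 | methyl 4-hydroxy-3-iodobenzoate | COC(=O)c1ccc(O)c(I)c1 | starting material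
2 | but-3-en-2-ol (racemic) | CC(O)C=C | starting material
3 | methyl 4-hydroxy-3-(3-oxobutyl)benzoate | COC(=O)c1ccc(O)c(CCC(C)=O)c1 | intermediate
4 | methyl 4-hydroxy-3-[(3E)-3-{2-[2-(trifluoromethyl)benzenesulfonyl]hydrazinylidene}butyl]benzoate | COC(=O)c1ccc(O)c(CC/C(C)=N/NS(=O)(=O)c2ccccc2C(F)(F)F)c1 | intermediate
5 | dihydro-β-ionone, 4-(2,6,6-trimethylcyclohex-1-en-1-yl)butan-2-one | CC(=O)CCC1=C(C)CCCC1(C)C | starting material
6 | diethyl 4-(2,6,6-trimethylcyclohex-1-en-1-yl)but-1-en-2-yl phosphate (not isolated) | C=C(CCC1=C(C)CCCC1(C)C)OP(=O)(OCC)OCC | intermediate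
7 | 2-(but-3-yn-1-yl)-1,3,3-trimethylcyclohex-1-ene | C#CCCC1=C(C)CCCC1(C)C | intermediate
8 | dimethyl[(1E)-2-methyl-4-(2,6,6-trimethylcyclohex-1-en-1-yl)but-1-en-1-yl]alane (not isolated) | C[Al](C)/C=C(\C)CCC1=C(C)CCCC1(C)C | intermediate
9 | 2-[(3E)-4-iodo-3-methylbut-3-en-1-yl]-1,3,3-trimethylcyclohex-1-ene | I/C=C(\C)CCC1=C(C)CCCC1(C)C | intermediate
10 | 1,3,3-trimethyl-2-[(3E)-3-methylhex-3-en-5-yn-1-yl]cyclohex-1-ene | C#C/C=C(\C)CCC1=C(C)CCCC1(C)C | intermediate
11 | chloro[(1E,3E)-4-methyl-6-(2,6,6-trimethylcyclohex-1-en-1-yl)hexa-1,3-dien-1-yl]zirconocene (not isolated; cyclopentadienyl rings drawn σ-bonded) | Cl[Zr](C1C=CC=C1)(C1C=CC=C1)/C=C/C=C(\C)CCC1=C(C)CCCC1(C)C | intermediate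
12 | 2-[(3E,5E)-6-iodo-3-methylhexa-3,5-dien-1-yl]-1,3,3-trimethylcyclohex-1-ene | I/C=C/C=C(\C)CCC1=C(C)CCCC1(C)C | intermediate
13 | methyl 3-(3-diazobutyl)-4-hydroxybenzoate (not isolated; present as its lithium phenoxide) | COC(=O)c1ccc(O)c(CCC(C)=[N+]=[N-])c1 | intermediate
14 | methyl (2R)-2-methyl-2-[(1E,3E)-4-methyl-6-(2,6,6-trimethylcyclohex-1-en-1-yl)hexa-1,3-dien-1-yl]-3,4-dihydro-2H-chromene-6-carboxylate | CC1=C(CC/C(C)=C/C=C/[C@@]2(C)CCc3cc(C(=O)OC)ccc3O2)C(C)(C)CCC1 | intermediate
15 | (2R)-2-methyl-2-[(1E,3E)-4-methyl-6-(2,6,6-trimethylcyclohex-1-en-1-yl)hexa-1,3-dien-1-yl]-3,4-dihydro-2H-chromene-6-carboxylic acid | CC1=C(CC/C(C)=C/C=C/[C@@]2(C)CCc3cc(C(=O)O)ccc3O2)C(C)(C)CCC1 | target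

## Step count and risks

Total step count: 8.
Longest linear sequence: 6 steps (5 → 7 → 9 → 10 → 12 → 14 → 15, steps 3 to 8).

### Steps most likely to fail

**Step 7 (Proposed new method).**

What may go wrong:
- β-Hydride elimination at the σ-allyl stage may overtake ring closure.
- Facial discrimination between the methyl group and the arylethyl arm in the migratory insertion may be weak.
- Enantiopurity may erode through palladium–palladium exchange on the allyl complex.
- The diazoalkane may decay without catalysis.

The fallback uses known chemistry: it sets the stereocentre first and closes ring B by aryl–oxygen bond formation. It sets out from enyne 10 and comes back at 14. Commercial methyl 3-bromo-4-fluorobenzoate F1 is coupled with 2 in a Heck reaction (Pd(OAc)2, P(o-Tol)3, NaHCO3, DMF, 100 °C) to give methyl 4-fluoro-3-(3-oxobutyl)benzoate F2. Enyne 10 is hydrozirconated to 11 as in step 6 and transmetalated with Me2Zn to methyl[(1E,3E)-4-methyl-6-(2,6,6-trimethylcyclohex-1-en-1-yl)hexa-1,3-dien-1-yl]zinc F3. F3 is added to F2 in the presence of Ti(OiPr)4 and a catalytic twofold-symmetric bis(camphorsulfonamide) diol ligand built on trans-cyclohexane-1,2-diamine (catalytic asymmetric dienylation of ketones). This should give methyl 4-fluoro-3-[(3R,4E,6E)-3-hydroxy-3,7-dimethyl-9-(2,6,6-trimethylcyclohex-1-en-1-yl)nona-4,6-dien-1-yl]benzoate F4. KN(SiMe3)2 in THF/DMF then closes ring B by intramolecular SNAr at the fluorine-bearing carbon, which the para ester activates. The C2–O bond is not touched, so the configuration is kept and 14 results.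

**Step 6.**

What may go wrong: hydrozirconation of the conjugated enyne may be incomplete or unselective, and iodine may isomerise the light-sensitive iodo diene during iodinolysis.

The fallback replaces alkyne hydrometalation by a vinylene transfer. It sets out from 9 and comes back at 12. Stille coupling of 9 with an excess of (E)-1,2-bis(tributylstannyl)ethene (PdCl2(MeCN)2, DMF, 23 °C) should give tributyl[(1E,3E)-4-methyl-6-(2,6,6-trimethylcyclohex-1-en-1-yl)hexa-1,3-dien-1-yl]stannane F5. Fast tin–iodine exchange of F5 with I2 in CH2Cl2 at −78 °C then gives 12 with retention.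

**Step 1.**

What may go wrong: β-hydride elimination may run toward the benzylic side instead of the carbinol side, and the ortho-hydroxy ketone may undergo follow-up condensation under the coupling conditions.

The fallback separates C–C bond formation from adjustment of the oxidation level. It sets out from 1 and comes back at 3. Heck reaction of 1 with methyl vinyl ketone (Pd(OAc)2, n-Bu4NCl, NaHCO3, DMF, 60 °C) should give methyl 4-hydroxy-3-[(1E)-3-oxobut-1-en-1-yl]benzoate F6. Hydrogenation of its C=C bond (H2, palladium on carbon, EtOAc, 23 °C) then gives 3.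

## Further compounds

F1 | step 7 | methyl 3-bromo-4-fluorobenzoate | COC(=O)c1ccc(F)c(Br)c1
F2 | step 7 | methyl 4-fluoro-3-(3-oxobutyl)benzoate | COC(=O)c1ccc(F)c(CCC(C)=O)c1
F3 | step 7 | methyl[(1E,3E)-4-methyl-6-(2,6,6-trimethylcyclohex-1-en-1-yl)hexa-1,3-dien-1-yl]zinc | C[Zn]/C=C/C=C(\C)CCC1=C(C)CCCC1(C)C
F4 | step 7 | methyl 4-fluoro-3-[(3R,4E,6E)-3-hydroxy-3,7-dimethyl-9-(2,6,6-trimethylcyclohex-1-en-1-yl)nona-4,6-dien-1-yl]benzoate | CC1=C(CC/C(C)=C/C=C/[C@@](O)(C)CCc2cc(C(=O)OC)ccc2F)C(C)(C)CCC1
F5 | step 6 | tributyl[(1E,3E)-4-methyl-6-(2,6,6-trimethylcyclohex-1-en-1-yl)hexa-1,3-dien-1-yl]stannane | CCCC[Sn](CCCC)(CCCC)/C=C/C=C(\C)CCC1=C(C)CCCC1(C)C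
F6 | step 1 | methyl 4-hydroxy-3-[(1E)-3-oxobut-1-en-1-yl]benzoate | COC(=O)c1ccc(O)c(/C=C/C(C)=O)c1
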